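**Retrosynthetic overview**

1. Numbering (labdane): ring A = C1–C5 + C10; ring B = C5–C10; side chain C11–C16 on C9; C17 = formyl carbon on C8; C20 = methyl on C10.
2. Late disconnections: C8(OH)–C17 from ketone 20 (a hydroxymethyl nucleophile enters anti to the axial C20 methyl); the side chain from 9-vinyl compound 14 and (Z)-iodoenoate 16 by B-alkyl Suzuki coupling.
3. Enabling feature: in ring B the oxygen on C8 and the one-carbon branch C11 on C9 are vicinal, and C9 adjoins the quaternary C10. Ring B with an added C6=C7 double bond is therefore the retron of a [4+2] between a 1-silyloxydiene C5=C6–C7=C8–O and an enal C11(=O)–C9=C10(C20). The ring A carbons C1–C4 tie C10 to C5 as a four-atom tether that carries the C3 silyl ether next to the C4 gem-dimethyl group.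
4. Key disconnection: the ring-fusion bond C5–C10 (together with C8–C9) in an intramolecular Diels–Alder reaction of acyclic trienal 11. Rings A and B form in this one step, ring A through the tether and ring B as the cycloadduct ring.
5. Trienal 11 comes from ketone 1 + bromoenoate 2 (C1–C2), asymmetric ketone reduction (C3), cross-metathesis with crotonaldehyde 7 (C6=C7, C8) and silyl dienol ether formation.

Key step: step 8

Remark: 1 and 2 are assumed to be catalogue compounds; if 1 is not stocked it is one step from 2,2-dimethylpent-4-enoic acid and MeLi.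

**Route**

Step 1
Reactants: 1 3,3-dimethylhex-5-en-2-one; 2 methyl (2E)-4-bromo-3-methylbut-2-enoate
Product: 4 methyl (2E)-3,7,7-trimethyl-6-oxodeca-2,9-dienoate, via lithium enolate 3 (not isolated)
Conditions: LiN(i-Pr)2, THF, −78 °C; then 2, −78 → −30 °C
Reagents that add atoms: none
Why: Enolate alkylation (SN2 at the allylic bromide): deprotonation is possible only at the methyl group because the other α-carbon is quaternary, and the E geometry of the enoate is not touched.

Step 2
Reactants: 4 keto enoate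
Product: 5 methyl (2E,6R)-6-hydroxy-3,7,7-trimethyldeca-2,9-dienoate
Conditions: (S)-2-methyl-CBS-oxazaborolidine (10 mol%), catecholborane, PhMe, −78 °C; then aq. NaOH
Reagents that add atoms: none
Why: Corey–Bakshi–Shibata reduction: the tert-alkyl side of the ketone acts as the large group and the CH2 side as the small one, so hydride should reach the face that gives the (R)-alcohol (C3), while catecholborane at low temperature leaves the alkene and the enoate alone.

Step 3
Reactants: 5 hydroxy enoate
Product: 6 methyl (2E,6R)-6-[(tert-butyldimethylsilyl)oxy]-3,7,7-trimethyldeca-2,9-dienoate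
Conditions: TBSOTf, 2,6-lutidine, CH2Cl2, −78 → 0 °C
Reagents that add atoms: tert-butyldimethylsilyl trifluoromethanesulfonate, CC(C)(C)[Si](C)(C)OS(=O)(=O)C(F)(F)F
Why: Silyl ether formation with the silyl triflate, which is reactive enough for the hindered neopentyl-type secondary alcohol; this group later holds C3 equatorial in the key step.

Step 4
Reactants: 6 silyl ether; 7 (2E)-but-2-enal
Product: 8 methyl (2E,6R,9E)-6-[(tert-butyldimethylsilyl)oxy]-3,7,7-trimethyl-11-oxoundeca-2,9-dienoate
Conditions: second-generation Hoveyda–Grubbs catalyst RuCl2(=CH-C6H4-2-O-i-Pr)(H2IMes) (3 mol%), 7 (5 equiv), CH2Cl2, 40 °C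
Reagents that add atoms: none
Why: Olefin cross-metathesis: only the monosubstituted alkene reacts (the trisubstituted enoate alkene is inert), and the conjugated enal should form as the E isomer under thermodynamic control.

Step 5
Reactants: 8 enal
Product: 9 methyl (2E,6R,8E,10E)-6-[(tert-butyldimethylsilyl)oxy]-3,7,7-trimethyl-11-[(triethylsilyl)oxy]undeca-2,8,10-trienoate
Conditions: TESOTf, Et3N, Et2O, −78 → 0 °C
Reagents that add atoms: triethylsilyl trifluoromethanesulfonate, CC[Si](CC)(CC)OS(=O)(=O)C(F)(F)F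
Why: Silyl dienol ether formation by soft enolisation (O-silylation, then γ-deprotonation at C5, the only γ-position); the quaternary neighbour should enforce the E geometry of the new C5=C6 bond, and the ester is not enolised by the amine base.

Step 6
Reactants: 9 dienol ether ester
Product: 10 (2E,6R,8E,10E)-6-[(tert-butyldimethylsilyl)oxy]-3,7,7-trimethyl-11-[(triethylsilyl)oxy]undeca-2,8,10-trien-1-ol
Conditions: i-Bu2AlH (2.2 equiv), CH2Cl2, −78 °C; aq. Rochelle salt
Reagents that add atoms: none
Why: 1,2-Reduction of the enoate to the allylic alcohol by the aluminium hydride, which at −78 °C with a non-acidic work-up should leave both silyl groups, the dienol ether included, in place.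

Step 7
Reactants: 10 allylic alcohol
Product: 11 (2E,6R,8E,10E)-6-[(tert-butyldimethylsilyl)oxy]-3,7,7-trimethyl-11-[(triethylsilyl)oxy]undeca-2,8,10-trienal
Conditions: activated MnO2, CH2Cl2, rt; filtered and used directly
Reagents that add atoms: none
Why: Allylic alcohol oxidation on neutral MnO2 should give the E-enal without acid or base that would cleave the dienol ether or isomerise the enal.

Step 8
Reactants: 11 trienal
Product: 12 (1S,2R,4aS,6R,8aR)-6-[(tert-butyldimethylsilyl)oxy]-5,5,8a-trimethyl-2-[(triethylsilyl)oxy]-1,2,4a,5,6,7,8,8a-octahydronaphthalene-1-carbaldehyde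
Conditions: PhMe (0.01 M), BHT (cat.), 110 °C, base-washed sealed vessel
Reagents that add atoms: none
Why: Concerted, asynchronous normal-demand intramolecular [4+2] cycloaddition in which the silyloxy-raised HOMO of the diene C5=C6–C7=C8 meets the formyl-lowered LUMO of the enal C9=C10, the nucleophilic diene terminus C5 bonding to the enal β-carbon C10 ahead of C8–C9, so the electronic bias coincides with the regiochemistry imposed by the tether. The closest known reaction is the type 1 intramolecular Diels–Alder reaction of terminally activated deca-2,7,9-trienals with oxygenated dienes. Ring A closes by the C5–C10 bond across the four-atom tether C1–C4 (the tether becomes a chair-like six-membered ring, helped by the C4 gem-dimethyl group), and ring B closes as the cyclohexene of the cycloaddition (C5–C10 plus C8–C9, new alkene C6=C7). C5 and C10 (trans ring fusion) follow from the endo transition state of the E-enal, which places the formyl group and the cis-related C20 methyl under the diene and the tether exo; C9 is fixed by suprafacial addition to the E-alkene (formyl cis to the angular methyl), C8 by the E geometry of the silyl enol ether (erased later at the ketone stage), and the absolute sense by the C3 silyl ether, which stays equatorial on the chair-like tether so that only one diene face is reached. The step needs endo over exo selectivity, one π-face, and reaction at C=C instead of C=O; these rest on the formyl group at the dienophile terminus remote from the tether, on the C3 stereocentre next to the gem-dimethyl carbon, and on the absence of any Lewis acid.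

Step 9
Reactants: 12 cycloadduct
Product: 13 (1S,2R,4aS,6R,8aR)-6-[(tert-butyldimethylsilyl)oxy]-5,5,8a-trimethyl-2-[(triethylsilyl)oxy]decahydronaphthalene-1-carbaldehyde
Conditions: H2 (1 atm), Pd/C, EtOAc, rt
Reagents that add atoms: none
Why: Heterogeneous hydrogenation of the only C=C bond (cis-disubstituted C6=C7); no stereocentre is formed, and the aliphatic aldehyde and silyl ethers should be inert.

Step 10
Reactants: 13 saturated aldehyde
Product: 14 (1S,2R,4aS,6R,8aR)-6-[(tert-butyldimethylsilyl)oxy]-1-ethenyl-5,5,8a-trimethyl-2-[(triethylsilyl)oxy]decahydronaphthalene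
Conditions: Ph3PCH3Br, KN(SiMe3)2, THF, −78 → 0 °C
Reagents that add atoms: methyltriphenylphosphonium bromide, C[P+](c1ccccc1)(c1ccccc1)c1ccccc1.[Br-]
Why: Wittig methylenation: the small ylide should add to the hindered aldehyde faster than it enolises it, and C9 already holds the thermodynamically preferred equatorial configuration.

Step 11
Reactants: 15 methyl but-2-ynoate
Product: 16 methyl (2Z)-3-iodobut-2-enoate
Conditions: NaI, AcOH, 110 °C
Reagents that add atoms: sodium iodide, [Na+].[I-]
Why: Anti hydroiodination of the ynoate (conjugate addition of iodide, then protonation) should give the Z-iodoenoate, which fixes the side-chain alkene geometry.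

Step 12
Reactants: 14 vinyl compound; 16 methyl (2Z)-3-iodobut-2-enoate
Product: 18 methyl (2Z)-5-[(1S,2R,4aS,6R,8aR)-6-[(tert-butyldimethylsilyl)oxy]-5,5,8a-trimethyl-2-[(triethylsilyl)oxy]decahydronaphthalen-1-yl]-3-methylpent-2-enoate, via alkyl-9-BBN borane 17 (not isolated)
Conditions: 9-BBN, THF, rt; then 16, Pd(dppf)Cl2 (5 mol%), AsPh3, Cs2CO3, DMF/H2O, rt
Reagents that add atoms: 9-borabicyclo[3.3.1]nonane, [H]B1C2CCCC1CCC2 (its boron and carbon atoms stay in 17 only)
Why: Anti-Markovnikov hydroboration of the only alkene followed by B-alkyl Suzuki–Miyaura coupling, which proceeds with retention at the vinyl iodide and so should deliver the Z-enoate with C12–C13 formed.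

Step 13
Reactants: 18 bis-silyl ether
Product: 19 methyl (2Z)-5-[(1S,2R,4aS,6R,8aR)-6-[(tert-butyldimethylsilyl)oxy]-2-hydroxy-5,5,8a-trimethyldecahydronaphthalen-1-yl]-3-methylpent-2-enoate
Conditions: HF·pyridine, pyridine, THF, 0 °C
Reagents that add atoms: none
Why: Selective silyl ether cleavage: the secondary triethylsilyl ether should be removed much faster than the tert-butyldimethylsilyl ether at the neopentyl-type C3.

Step 14
Reactants: 19 C8 alcohol
Product: 20 methyl (2Z)-5-[(1S,4aS,6R,8aR)-6-[(tert-butyldimethylsilyl)oxy]-5,5,8a-trimethyl-2-oxodecahydronaphthalen-1-yl]-3-methylpent-2-enoate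
Conditions: Dess–Martin periodinane, CH2Cl2, rt
Reagents that add atoms: none
Why: Dess–Martin oxidation of the only free alcohol; the C9 centre α to the new ketone carries its chain equatorial and cis to the C10 methyl, the favoured arrangement, so epimerisation is not a threat.

Step 15
Reactants: 20 ketone
Product: 22 methyl (2Z)-5-[(1S,2R,4aS,6R,8aR)-6-[(tert-butyldimethylsilyl)oxy]-2-hydroxy-2-(hydroxymethyl)-5,5,8a-trimethyldecahydronaphthalen-1-yl]-3-methylpent-2-enoate, via silylmethyl carbinol 21 (not isolated)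
Conditions: (i-PrO)Me2SiCH2MgCl, CeCl3, THF, −78 → 0 °C; then KF, KHCO3, 30% H2O2, THF/MeOH, rt
Reagents that add atoms: (isopropoxydimethylsilyl)methylmagnesium chloride, CC(C)O[Si](C)(C)C[Mg]Cl; hydrogen peroxide, OO
Why: Nucleophilic hydroxymethylation (Grignard addition, then Tamao–Fleming oxidation of C–Si to C–OH): the axial approach to C8 is blocked by the 1,3-diaxial C20 methyl, so the reagent should enter equatorially and give the axial tertiary alcohol cis to C20 with C17 equatorial, the ketone reacting in preference to the β,β-disubstituted enoate.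

Step 16
Reactants: 22 diol
Product: 23 methyl (2Z)-5-[(1S,2R,4aS,6R,8aR)-6-[(tert-butyldimethylsilyl)oxy]-2-formyl-2-hydroxy-5,5,8a-trimethyldecahydronaphthalen-1-yl]-3-methylpent-2-enoate
Conditions: SO3·pyridine, DMSO, i-Pr2NEt, CH2Cl2, 0 °C
Reagents that add atoms: none
Why: Parikh–Doering oxidation: only the primary alcohol can be oxidised (the other free hydroxyl is tertiary), and activated DMSO does not cleave the 1,2-diol.

Step 17
Reactants: 23 silyl-protected hydroxy aldehyde
Product: 24 methyl (2Z)-5-[(1S,2R,4aS,6R,8aR)-2-formyl-2,6-dihydroxy-5,5,8a-trimethyldecahydronaphthalen-1-yl]-3-methylpent-2-enoate (target)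
Conditions: 48% aq. HF, MeCN, 0 °C → rt
Reagents that add atoms: none
Why: Acidic fluoride desilylation of the last silyl ether under non-basic conditions that should leave the α-hydroxy aldehyde and the Z-enoate unchanged.

**Compound list**

1 | 3,3-dimethylhex-5-en-2-one | CC(=O)C(C)(C)CC=C | starting material
2 | methyl (2E)-4-bromo-3-methylbut-2-enoate | COC(=O)/C=C(C)/CBr | starting material
3 | lithium 3,3-dimethylhexa-1,5-dien-2-olate (lithium enolate of 1) | [Li]OC(=C)C(C)(C)CC=C | intermediate
4 | methyl (2E)-3,7,7-trimethyl-6-oxodeca-2,9-dienoate | COC(=O)/C=C(\C)CCC(=O)C(C)(C)CC=C | intermediate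
5 | methyl (2E,6R)-6-hydroxy-3,7,7-trimethyldeca-2,9-dienoate | COC(=O)/C=C(\C)CC[C@@H](O)C(C)(C)CC=C | intermediate
6 | methyl (2E,6R)-6-[(tert-butyldimethylsilyl)oxy]-3,7,7-trimethyldeca-2,9-dienoate | COC(=O)/C=C(\C)CC[C@@H](O[Si](C)(C)C(C)(C)C)C(C)(C)CC=C | intermediate
7 | (2E)-but-2-enal (crotonaldehyde) | C/C=C/C=O | starting material
8 | methyl (2E,6R,9E)-6-[(tert-butyldimethylsilyl)oxy]-3,7,7-trimethyl-11-oxoundeca-2,9-dienoate | COC(=O)/C=C(\C)CC[C@@H](O[Si](C)(C)C(C)(C)C)C(C)(C)C/C=C/C=O | intermediate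
9 | methyl (2E,6R,8E,10E)-6-[(tert-butyldimethylsilyl)oxy]-3,7,7-trimethyl-11-[(triethylsilyl)oxy]undeca-2,8,10-trienoate | COC(=O)/C=C(\C)CC[C@@H](O[Si](C)(C)C(C)(C)C)C(C)(C)/C=C/C=C/O[Si](CC)(CC)CC | intermediate
10 | (2E,6R,8E,10E)-6-[(tert-butyldimethylsilyl)oxy]-3,7,7-trimethyl-11-[(triethylsilyl)oxy]undeca-2,8,10-trien-1-ol | OC/C=C(\C)CC[C@@H](O[Si](C)(C)C(C)(C)C)C(C)(C)/C=C/C=C/O[Si](CC)(CC)CC | intermediate
11 | (2E,6R,8E,10E)-6-[(tert-butyldimethylsilyl)oxy]-3,7,7-trimethyl-11-[(triethylsilyl)oxy]undeca-2,8,10-trienal | O=C/C=C(\C)CC[C@@H](O[Si](C)(C)C(C)(C)C)C(C)(C)/C=C/C=C/O[Si](CC)(CC)CC | intermediate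
12 | (1S,2R,4aS,6R,8aR)-6-[(tert-butyldimethylsilyl)oxy]-5,5,8a-trimethyl-2-[(triethylsilyl)oxy]-1,2,4a,5,6,7,8,8a-octahydronaphthalene-1-carbaldehyde (trans-fused; CHO, OSiEt3, OTBS and 8a-CH3 on one face) | O=C[C@H]1[C@]2(C)CC[C@@H](O[Si](C)(C)C(C)(C)C)C(C)(C)[C@H]2C=C[C@H]1O[Si](CC)(CC)CC | intermediate
13 | (1S,2R,4aS,6R,8aR)-6-[(tert-butyldimethylsilyl)oxy]-5,5,8a-trimethyl-2-[(triethylsilyl)oxy]decahydronaphthalene-1-carbaldehyde | O=C[C@H]1[C@]2(C)CC[C@@H](O[Si](C)(C)C(C)(C)C)C(C)(C)[C@H]2CC[C@H]1O[Si](CC)(CC)CC | intermediate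
14 | (1S,2R,4aS,6R,8aR)-6-[(tert-butyldimethylsilyl)oxy]-1-ethenyl-5,5,8a-trimethyl-2-[(triethylsilyl)oxy]decahydronaphthalene | C=C[C@H]1[C@]2(C)CC[C@@H](O[Si](C)(C)C(C)(C)C)C(C)(C)[C@H]2CC[C@H]1O[Si](CC)(CC)CC | intermediate
15 | methyl but-2-ynoate | CC#CC(=O)OC | starting material
16 | methyl (2Z)-3-iodobut-2-enoate | COC(=O)/C=C(/C)I | intermediate
17 | 9-{2-[(1S,2R,4aS,6R,8aR)-6-[(tert-butyldimethylsilyl)oxy]-5,5,8a-trimethyl-2-[(triethylsilyl)oxy]decahydronaphthalen-1-yl]ethyl}-9-borabicyclo[3.3.1]nonane | C12CCCC(CCC1)B2CC[C@H]1[C@]2(C)CC[C@@H](O[Si](C)(C)C(C)(C)C)C(C)(C)[C@H]2CC[C@H]1O[Si](CC)(CC)CC | intermediate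
18 | methyl (2Z)-5-[(1S,2R,4aS,6R,8aR)-6-[(tert-butyldimethylsilyl)oxy]-5,5,8a-trimethyl-2-[(triethylsilyl)oxy]decahydronaphthalen-1-yl]-3-methylpent-2-enoate | COC(=O)/C=C(/C)CC[C@H]1[C@]2(C)CC[C@@H](O[Si](C)(C)C(C)(C)C)C(C)(C)[C@H]2CC[C@H]1O[Si](CC)(CC)CC | intermediate
19 | methyl (2Z)-5-[(1S,2R,4aS,6R,8aR)-6-[(tert-butyldimethylsilyl)oxy]-2-hydroxy-5,5,8a-trimethyldecahydronaphthalen-1-yl]-3-methylpent-2-enoate | COC(=O)/C=C(/C)CC[C@H]1[C@]2(C)CC[C@@H](O[Si](C)(C)C(C)(C)C)C(C)(C)[C@H]2CC[C@H]1O | intermediate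
20 | methyl (2Z)-5-[(1S,4aS,6R,8aR)-6-[(tert-butyldimethylsilyl)oxy]-5,5,8a-trimethyl-2-oxodecahydronaphthalen-1-yl]-3-methylpent-2-enoate | COC(=O)/C=C(/C)CC[C@H]1[C@]2(C)CC[C@@H](O[Si](C)(C)C(C)(C)C)C(C)(C)[C@H]2CCC1=O | intermediate
21 | methyl (2Z)-5-[(1S,2R,4aS,6R,8aR)-6-[(tert-butyldimethylsilyl)oxy]-2-hydroxy-2-{[dimethyl(propan-2-yloxy)silyl]methyl}-5,5,8a-trimethyldecahydronaphthalen-1-yl]-3-methylpent-2-enoate | COC(=O)/C=C(/C)CC[C@H]1[C@]2(C)CC[C@@H](O[Si](C)(C)C(C)(C)C)C(C)(C)[C@H]2CC[C@]1(O)C[Si](C)(C)OC(C)C | intermediate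
22 | methyl (2Z)-5-[(1S,2R,4aS,6R,8aR)-6-[(tert-butyldimethylsilyl)oxy]-2-hydroxy-2-(hydroxymethyl)-5,5,8a-trimethyldecahydronaphthalen-1-yl]-3-methylpent-2-enoate | COC(=O)/C=C(/C)CC[C@H]1[C@]2(C)CC[C@@H](O[Si](C)(C)C(C)(C)C)C(C)(C)[C@H]2CC[C@]1(O)CO | intermediate
23 | methyl (2Z)-5-[(1S,2R,4aS,6R,8aR)-6-[(tert-butyldimethylsilyl)oxy]-2-formyl-2-hydroxy-5,5,8a-trimethyldecahydronaphthalen-1-yl]-3-methylpent-2-enoate | COC(=O)/C=C(/C)CC[C@H]1[C@]2(C)CC[C@@H](O[Si](C)(C)C(C)(C)C)C(C)(C)[C@H]2CC[C@]1(O)C=O | intermediate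
24 | methyl (2Z)-5-[(1S,2R,4aS,6R,8aR)-2-formyl-2,6-dihydroxy-5,5,8a-trimethyldecahydronaphthalen-1-yl]-3-methylpent-2-enoate | COC(=O)/C=C(/C)CC[C@H]1[C@]2(C)CC[C@@H](O)C(C)(C)[C@H]2CC[C@]1(O)C=O | target

**Step count and risks**

Total step count: 17. Longest linear sequence: 16 steps (steps 1–10 and 12–17, from ketone 1); step 11 is a one-step branch.

Steps most likely to fail:

Step 8. The closure at the congested C5–C10 bond may be slow, so that E/Z isomerisation or self-condensation of the enal and exo closure (cis ring fusion) compete. The fallback sets out from ester 9 and returns at aldehyde 12. The enoate of 9 is configurationally stable and tolerates a Lewis acid. With Me2AlCl in CH2Cl2 (−78 → −20 °C) the closure should become a polar, stepwise annulation: C5 adds to C10 of the complexed enoate (Mukaiyama–Michael closure of ring A), and the aluminium enolate then closes on the C8 oxocarbenium ion. This would give methyl ester F1 with the same endo topology. Reduction with i-Bu2AlH gives primary alcohol F2, and Dess–Martin oxidation leads back to 12.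

Step 15. The Grignard reagent may enolise the hindered α-branched ketone or attack the enoate, and the basic peroxide of the oxidation may damage the Z-enoate. The fallback sets out from ketone 20 and returns at diol 22. A samarium Barbier reaction (SmI2, (4-methoxybenzyloxy)methyl chloride, THF, rt) generates a non-basic alkoxymethyl-samarium species that adds to ketones in the presence of esters. Approach along the same equatorial trajectory would give the 4-methoxybenzyl ether F3. DDQ in CH2Cl2/pH 7 buffer then frees 22.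

Step 1. Proton exchange between the unstabilised lithium enolate and the γ-acidic bromoenoate (or the product) may lead to polyalkylation and recovered ketone. The fallback sets out from ketone 1 and returns at keto enoate 4. Acylation of 1 with dimethyl carbonate (NaH, THF, reflux) gives β-keto ester F4. Its soft enolate is alkylated with 2 (K2CO3, acetone) to the alkylated β-keto ester F5. Krapcho demethoxycarbonylation (LiCl, wet DMSO, 140 °C) then gives 4.

Further compounds
F1 | step 8 | methyl (1S,2R,4aS,6R,8aR)-6-[(tert-butyldimethylsilyl)oxy]-5,5,8a-trimethyl-2-[(triethylsilyl)oxy]-1,2,4a,5,6,7,8,8a-octahydronaphthalene-1-carboxylate | COC(=O)[C@H]1[C@]2(C)CC[C@@H](O[Si](C)(C)C(C)(C)C)C(C)(C)[C@H]2C=C[C@H]1O[Si](CC)(CC)CC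
F2 | step 8 | [(1R,2R,4aS,6R,8aR)-6-[(tert-butyldimethylsilyl)oxy]-5,5,8a-trimethyl-2-[(triethylsilyl)oxy]-1,2,4a,5,6,7,8,8a-octahydronaphthalen-1-yl]methanol | OC[C@H]1[C@]2(C)CC[C@@H](O[Si](C)(C)C(C)(C)C)C(C)(C)[C@H]2C=C[C@H]1O[Si](CC)(CC)CC
F3 | step 15 | methyl (2Z)-5-[(1S,2R,4aS,6R,8aR)-6-[(tert-butyldimethylsilyl)oxy]-2-hydroxy-2-{[(4-methoxyphenyl)methoxy]methyl}-5,5,8a-trimethyldecahydronaphthalen-1-yl]-3-methylpent-2-enoate | COC(=O)/C=C(/C)CC[C@H]1[C@]2(C)CC[C@@H](O[Si](C)(C)C(C)(C)C)C(C)(C)[C@H]2CC[C@]1(O)COCc1ccc(OC)cc1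
F4 | step 1 | methyl 4,4-dimethyl-3-oxohept-6-enoate | COC(=O)CC(=O)C(C)(C)CC=C
F5 | step 1 | methyl (2E)-5-(methoxycarbonyl)-3,7,7-trimethyl-6-oxodeca-2,9-dienoate (either configuration at C5) | COC(=O)/C=C(\C)CC(C(=O)OC)C(=O)C(C)(C)CC=C
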